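**Assumptions:** The target SMILES corresponds to (3S,6E)-1-(3,4-dihydroxyphenyl)-7-(4-hydroxyphenyl)hept-6-en-3-yl acetate. The sense of induction in Step 3 cannot be predicted with confidence, so the ligand enantiomer that delivers (R)-7 must be identified on the first run (Mosher ester after TES removal).

## Retrosynthetic overview

1. Target ⇐ fluoride desilylation of the tris-TIPS acetate ⇐ acetylation of the (3S)-alcohol. No ring is formed anywhere; both arenes are bought intact.
2. C5–C6 disconnection: B-alkyl Suzuki coupling of the vinyl group of a chiral 5-aryl-pent-1-en-3-ol silyl ether with an (E)-styryl iodide made from 4-hydroxybenzaldehyde.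
3. C1–aryl disconnection (key step): enantiotopic-group-selective anti-Markovnikov hydroarylation of achiral divinyl carbinol TES ether with protected 4-bromocatechol. This breaks the mirror symmetry and sets C3.
4. The C1–C5 core with its oxygen is penta-1,4-dien-3-ol, elaborated in both directions. The styrene is installed only after the CuH step, because CuH would attack it.

## Route

**Step 1**
Reactants: 1 penta-1,4-dien-3-ol; 2 chlorotriethylsilane
Product: 3 triethyl(penta-1,4-dien-3-yloxy)silane (achiral, Cs-symmetric)
Conditions: TESCl, imidazole, CH2Cl2, 0 °C → rt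
Reagents that add atoms: TESCl, CC[Si](Cl)(CC)CC
Why: Standard O-silylation; the silyl ether cannot ionise under Pd(0) (an allylic acetate would) and gives the bulky allylic substituent needed for facial bias in Step 3.

**Step 2**
Reactants: 4 4-bromocatechol; 5 chlorotriisopropylsilane
Product: 6 4-bromo-1,2-bis(triisopropylsilyloxy)benzene
Conditions: TIPSCl (2.4 equiv), imidazole, cat. DMAP, DMF, 50 °C
Reagents that add atoms: TIPSCl, CC(C)[Si](Cl)(C(C)C)C(C)C
Why: Phenol silylation; aryl TIPS ethers tolerate NaOTMS, aqueous K3PO4 and dilute acid, and are removed by fluoride without touching an acetate or styrene.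

**Step 3 (key step)**
Reactants: 3 triethyl(penta-1,4-dien-3-yloxy)silane (1.0 equiv); 6 4-bromo-1,2-bis(triisopropylsilyloxy)benzene (1.1 equiv)
Product: 7 (R)-triethyl{[5-(3,4-bis(triisopropylsilyloxy)phenyl)pent-1-en-3-yl]oxy}silane
Conditions: Cu(OAc)2 (5 mol%), DTBM-SEGPHOS (5.5 mol%, its enantiomer chosen for (R)-7), [Pd(cinnamyl)Cl]2 (2 mol%), BrettPhos (4.4 mol%), MePh2SiH (2.5 equiv), NaOTMS (2 equiv), THF, 40 °C
Reagents that add atoms: none (only 3 and 6; H comes from the silane)
Why: Proposed new method: L*CuH adds irreversibly and anti-Markovnikov to one vinyl group (Cu on the terminal carbon, so no β-silyloxy elimination), and the primary alkyl-copper transmetalates to ArPd(BrettPhos)Br and reductively eliminates to form C1–aryl. The chiral CuH has a π-facial preference, and only one of the two enantiotopic vinyl groups can present that face in its low-A(1,3)-strain conformer (allylic C–H in plane, OTES away from Cu), so the choice of vinyl group sets C3. Mono-adduct formed at the "wrong" vinyl retains the fast-reacting vinyl and is siphoned off to the achiral bis-aryl by-product, which raises ee with conversion. The closest known reactions are CuH/Pd dual-catalysed anti-Markovnikov hydroarylation of terminal alkenes with aryl bromides and the enantiotopic-group-selective Sharpless epoxidation of divinyl carbinol.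

**Step 4**
Reactants: 8 4-hydroxybenzaldehyde; 5 chlorotriisopropylsilane
Product: 9 4-(triisopropylsilyloxy)benzaldehyde
Conditions: TIPSCl, imidazole, DMF, rt
Reagents that add atoms: TIPSCl, CC(C)[Si](Cl)(C(C)C)C(C)C
Why: Routine phenol silylation of a cheap aromatic aldehyde.

**Step 5**
Reactants: 9 4-(triisopropylsilyloxy)benzaldehyde; 10 iodoform
Product: 11 (E)-[4-(2-iodovinyl)phenoxy]triisopropylsilane
Conditions: CrCl2 (6 equiv), CHI3 (2 equiv), dioxane/THF 6:1, 0 °C → rt
Reagents that add atoms: iodoform, IC(I)I
Why: Takai olefination gives the (E)-vinyl iodide from an aryl aldehyde with high E-selectivity, improved in dioxane-rich solvent; the minor Z isomer is removed by chromatography.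

**Step 6**
Reactants: 7 (R)-TES ether from Step 3; 11 (E)-[4-(2-iodovinyl)phenoxy]triisopropylsilane
Product: 13 (3S,6E)-1-[3,4-bis(triisopropylsilyloxy)phenyl]-7-[4-(triisopropylsilyloxy)phenyl]hept-6-en-3-ol, via its TES ether 12 (not isolated)
Conditions: 9-BBN (1.3 equiv), THF, 0 °C → rt; then 3 M aq K3PO4, 11 (1.15 equiv), Pd(dppf)Cl2 (5 mol%), DMF, rt; then 2 M HCl to pH 1, MeOH, rt, 1 h
Reagents that add atoms: none (only 7 and 11; 9-BBN delivers H)
Why: Terminal-selective 9-BBN hydroboration followed by B-alkyl Suzuki–Miyaura coupling forms C5–C6 with retention of the E geometry. C3 is not involved (its descriptor changes from R to S only because CIP priorities change), and dilute acid removes the secondary TES ether while the aryl TIPS ethers survive.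

**Step 7**
Reactants: 13 the (3S,6E)-alcohol; 14 acetic anhydride
Product: 15 (3S,6E)-1-[3,4-bis(triisopropylsilyloxy)phenyl]-7-[4-(triisopropylsilyloxy)phenyl]hept-6-en-3-yl acetate
Conditions: Ac2O, pyridine, cat. DMAP, CH2Cl2, rt
Reagents that add atoms: acetic anhydride, CC(=O)OC(C)=O
Why: DMAP-catalysed O-acylation of the only free hydroxyl, with retention at C3.

**Step 8**
Reactants: 15 the tris-TIPS acetate
Product: 16 (3S,6E)-1-(3,4-dihydroxyphenyl)-7-(4-hydroxyphenyl)hept-6-en-3-yl acetate (target)
Conditions: TBAF (3.5 equiv), AcOH (4 equiv), THF, 0 °C, under Ar; pH 5 buffer work-up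
Reagents that add atoms: none
Why: Fluoride cleaves aryl silyl ethers rapidly, and AcOH buffering keeps the phenoxides protonated so the secondary acetate, the styrene and the air-sensitive catechol survive.

## Compound list

1 | penta-1,4-dien-3-ol | C=CC(O)C=C | starting material
2 | chlorotriethylsilane | CC[Si](Cl)(CC)CC | starting material (reagent)
3 | triethyl(penta-1,4-dien-3-yloxy)silane | C=CC(O[Si](CC)(CC)CC)C=C | intermediate
4 | 4-bromocatechol | Oc1ccc(Br)cc1O | starting material
5 | chlorotriisopropylsilane | CC(C)[Si](Cl)(C(C)C)C(C)C | starting material (reagent)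
6 | 4-bromo-1,2-bis(triisopropylsilyloxy)benzene | CC(C)[Si](Oc1ccc(Br)cc1O[Si](C(C)C)(C(C)C)C(C)C)(C(C)C)C(C)C | intermediate
7 | (R)-triethyl{[5-(3,4-bis(triisopropylsilyloxy)phenyl)pent-1-en-3-yl]oxy}silane | C=C[C@H](O[Si](CC)(CC)CC)CCc1ccc(O[Si](C(C)C)(C(C)C)C(C)C)c(O[Si](C(C)C)(C(C)C)C(C)C)c1 | intermediate
8 | 4-hydroxybenzaldehyde | O=Cc1ccc(O)cc1 | starting material
9 | 4-(triisopropylsilyloxy)benzaldehyde | O=Cc1ccc(O[Si](C(C)C)(C(C)C)C(C)C)cc1 | intermediate
10 | iodoform | IC(I)I | starting material (reagent)
11 | (E)-[4-(2-iodovinyl)phenoxy]triisopropylsilane | I/C=C/c1ccc(O[Si](C(C)C)(C(C)C)C(C)C)cc1 | intermediate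
12 | (3S,6E)-TES ether of 13 | CC[Si](CC)(CC)O[C@@H](CC/C=C/c1ccc(O[Si](C(C)C)(C(C)C)C(C)C)cc1)CCc1ccc(O[Si](C(C)C)(C(C)C)C(C)C)c(O[Si](C(C)C)(C(C)C)C(C)C)c1 | intermediate (not isolated)
13 | (3S,6E)-1-[3,4-bis(triisopropylsilyloxy)phenyl]-7-[4-(triisopropylsilyloxy)phenyl]hept-6-en-3-ol | O[C@@H](CC/C=C/c1ccc(O[Si](C(C)C)(C(C)C)C(C)C)cc1)CCc1ccc(O[Si](C(C)C)(C(C)C)C(C)C)c(O[Si](C(C)C)(C(C)C)C(C)C)c1 | intermediate
14 | acetic anhydride | CC(=O)OC(C)=O | starting material (reagent)
15 | (3S,6E)-1-[3,4-bis(triisopropylsilyloxy)phenyl]-7-[4-(triisopropylsilyloxy)phenyl]hept-6-en-3-yl acetate | CC(=O)O[C@@H](CC/C=C/c1ccc(O[Si](C(C)C)(C(C)C)C(C)C)cc1)CCc1ccc(O[Si](C(C)C)(C(C)C)C(C)C)c(O[Si](C(C)C)(C(C)C)C(C)C)c1 | intermediate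
16 | (3S,6E)-1-(3,4-dihydroxyphenyl)-7-(4-hydroxyphenyl)hept-6-en-3-yl acetate | CC(=O)O[C@@H](CC/C=C/c1ccc(O)cc1)CCc1ccc(O)c(O)c1 | target

## Step count and risks

Total steps: 8. The TES cleavage is telescoped into the work-up of Step 6; run separately it would add one step.
Longest linear sequence: 5 (Steps 1, 3, 6, 7, 8).

Steps most likely to fail:

1. **Step 3** (the enantiotopic-group selectivity is unprecedented; over-arylation and low ee are the main risks). Fallback: desymmetrise 1 by Sharpless asymmetric epoxidation, which is established for this substrate, and use the epoxide as a masked vinyl group. Carry out the 9-BBN/Suzuki coupling on the free vinyl, deoxygenate the epoxide stereospecifically back to the alkene, then do the second hydroboration/coupling. This adds two steps but gives predictable absolute configuration.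
2. **Step 6** (incomplete hydroboration, protodeboronation, or E/Z erosion carried over from 11). Fallback: change the bond formed. Hydroborate and oxidise 7 to the primary alcohol, oxidise to the aldehyde, and build C6=C7 by Julia–Kocienski olefination with 4-(TIPSO)benzyl 1-phenyltetrazol-5-yl sulfone, which is E-selective.
3. **Step 8** (acetate loss, catechol oxidation, or oligomerisation of the 4-hydroxystyrene). Fallback: change the protecting-group logic. Desilylate 13 fully first, peracetylate to the tetraacetate, then cleave only the three aryl acetates chemoselectively (NH4OAc, aqueous MeOH, rt), leaving the secondary alkyl acetate.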